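**Retrosynthetic overview**
- Feature: C1, the diarylmethine carbon, carries two identical 2,4,5-trimethoxyphenyl rings. Each ring is bonded through the carbon that is C5, the most electron-rich CH, of 1,2,4-trimethoxybenzene. C1–C2(OH)–C3 is the chain of lactaldehyde, with C1 as the former carbonyl carbon.
- Target ⇒ (debenzylation) its O-benzyl ether ⇒ (both C1–aryl bonds cut together, double Friedel–Crafts/Baeyer condensation) (R)-2-(benzyloxy)propanal + 2 × 1,2,4-trimethoxybenzene.
- (R)-2-(Benzyloxy)propanal ⇒ (ester half-reduction) methyl (R)-2-(benzyloxy)propanoate ⇒ (base-free O-benzylation) methyl (R)-lactate + benzyl bromide.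
- No ring is formed at any stage, since both benzene rings are bought intact. The only stereocentre (C2) comes from the chiral pool, and its C–O and C–H bonds are never broken.

Key step: step 3

Remark on the chemistry: the target SMILES encodes R at C2. The priority order O > C1 > C3 > H holds in every compound from 1 to 10, so the descriptor stays R as long as the configuration is retained. Methyl (R)-lactate (the D-series ester) is therefore the correct chiral-pool input.

**Step 1**
Reactants: 1 methyl (R)-lactate; 2 benzyl bromide
Product: 3 methyl (R)-2-(benzyloxy)propanoate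
Conditions: BnBr (1.3 equiv), Ag2O (1.0 equiv), 4 Å MS, Et2O, 0 °C → rt, dark
Reagents that add atoms: benzyl bromide (compound 2), BrCc1ccccc1
Why: In this silver(I)-assisted Williamson-type O-alkylation, Ag2O acts as halophile and acid scavenger, so no free alkoxide or enolate should arise, the acidic C2–H next to the ester is left alone, and C2 is retained because only the O–H bond is broken.

**Step 2**
Reactants: 3 methyl (R)-2-(benzyloxy)propanoate
Product: 5 (R)-2-(benzyloxy)propanal, via aluminium hemiacetal 4 (not isolated)
Conditions: DIBAL-H (1.1 equiv, hexanes), CH2Cl2, −78 °C; MeOH, −78 °C; aq. Rochelle salt, rt; crude aldehyde used at once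
Reagents that add atoms: none
Why: In this partial ester reduction with DIBAL-H, the tetrahedral aluminium hemiacetal 4, held by chelation to the benzyloxy oxygen, should persist at −78 °C until the hydride is destroyed, so the aldehyde is released only on work-up and C2 sees no base.

**Step 3**
Reactants: 5 (R)-2-(benzyloxy)propanal; 6 1,2,4-trimethoxybenzene (two molecules are incorporated)
Product: 9 (R)-2-(benzyloxy)-1,1-bis(2,4,5-trimethoxyphenyl)propane, via benzylic carbinol 7 (not isolated), via benzylic cation 8 (not isolated)
Conditions: 6 (3.0 equiv), Sc(OTf)3 (10 mol %), 4 Å MS, CH2Cl2, −40 → 0 °C, slow addition of 5; aq. NaHCO3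
Reagents that add atoms: 1,2,4-trimethoxybenzene (compound 6), COc1ccc(OC)c(OC)c1
Why: Sc(III) activates the carbonyl of 5 (plausibly as a five-membered chelate that also engages the benzyloxy oxygen), and C5 of 6 attacks the carbonyl carbon in a Friedel–Crafts hydroxyalkylation to give carbinol 7 as a mixture of C1 epimers that is of no consequence. The same catalyst ionises 7 to the 2,4,5-trimethoxybenzylic cation 8, whose charge is shared by the ortho and para methoxy oxygens, and a second molecule of 6 captures it at C5 in a Friedel–Crafts alkylation, so both C1–aryl bonds arise in one flask with water as the only other product. The closest known reaction type is the Baeyer condensation of aldehydes with electron-rich arenes and heteroarenes to 1,1-diarylalkanes, triarylmethanes, dipyrromethanes and bis(indolyl)methanes, and each half (Sc(OTf)3-promoted carbonyl addition at low temperature, Sc(OTf)3-catalysed arylation with benzylic alcohols) is established on its own. No ring is closed and no new stereocentre remains, since C1 ends with two identical aryl groups, while C2 keeps the lactate configuration because neither its C–O nor its C–H bond takes part. Regioselectivity on the arene is secured by 6 itself: C5 is para to the 2-methoxy and ortho to the 4-methoxy group and unhindered, C3 is wedged between two methoxy groups, and C6 is activated by one methoxy group only. Chemoselectivity requires that arylation outrun enolisation of 5 and that capture of 8 outrun a C2→C1 hydride shift, loss of the C2 proton or attack by the unactivated phenyl ring of the benzyl ether, and this is served by the base-free medium, the low temperature, the slow addition of 5 into a threefold excess of the far more nucleophilic arene and the high intrinsic stabilisation of 8.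

**Step 4**
Reactants: 9 (R)-2-(benzyloxy)-1,1-bis(2,4,5-trimethoxyphenyl)propane
Product: 10 (R)-1,1-bis(2,4,5-trimethoxyphenyl)propan-2-ol
Conditions: H2 (1 atm), 10% Pd/C, EtOAc/EtOH, rt
Reagents that add atoms: none
Why: In this catalytic hydrogenolysis of a benzyl ether, O–CH2Ph is the only benzylic C–O bond present, so the homobenzylic C2–O bond, the six aryl methyl ethers and the C1–H diarylmethine should stay untouched and C2 is delivered unchanged as R.

**Compound list**
1 | methyl (R)-lactate | C[C@@H](O)C(=O)OC | starting material
2 | benzyl bromide | BrCc1ccccc1 | starting material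
3 | methyl (R)-2-(benzyloxy)propanoate | C[C@@H](OCc1ccccc1)C(=O)OC | intermediate
4 | [(2R)-2-(benzyloxy)-1-methoxypropoxy]diisobutylaluminium (aluminium hemiacetal, C1 epimers, not isolated) | C[C@@H](OCc1ccccc1)C(OC)O[Al](CC(C)C)CC(C)C | intermediate
5 | (R)-2-(benzyloxy)propanal | C[C@@H](OCc1ccccc1)C=O | intermediate
6 | 1,2,4-trimethoxybenzene | COc1ccc(OC)c(OC)c1 | starting material
7 | (2R)-2-(benzyloxy)-1-(2,4,5-trimethoxyphenyl)propan-1-ol (C1 epimers, not isolated) | C[C@@H](OCc1ccccc1)C(O)c1cc(OC)c(OC)cc1OC | intermediate
8 | (2R)-2-(benzyloxy)-1-(2,4,5-trimethoxyphenyl)propan-1-ylium (not isolated) | C[C@@H](OCc1ccccc1)[CH+]c1cc(OC)c(OC)cc1OC | intermediate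
9 | (R)-2-(benzyloxy)-1,1-bis(2,4,5-trimethoxyphenyl)propane | C[C@@H](OCc1ccccc1)C(c1cc(OC)c(OC)cc1OC)c1cc(OC)c(OC)cc1OC | intermediate
10 | (R)-1,1-bis(2,4,5-trimethoxyphenyl)propan-2-ol | COc1cc(OC)c(C(c2cc(OC)c(OC)cc2OC)[C@@H](C)O)cc1OC | target

**Total step count:** 4
**Longest linear sequence:** 4 (1 → 3 → 5 → 9 → 10)

**Steps most likely to fail**

(a) Step 3.
- Risks: the C2 hydride may migrate to the cationic C1, or the C2 proton may be lost, before the second arene arrives. Either event would drain material and erase the stereocentre. Enolisation or self-condensation of the aldehyde before the first attack is also possible, as is cyclisation of the cation onto the phenyl ring of its own benzyl ether.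
- Fallback route: it sets out from 3 and 6 and returns at 9. Compound 6 is brominated at C5 (NBS, MeCN, 0 °C) to 1-bromo-2,4,5-trimethoxybenzene F1. Bromine–lithium exchange (n-BuLi, THF, −78 °C) gives 2,4,5-trimethoxyphenyllithium F2. A little over two equivalents of F2 add to ester 3, passing in the flask through (R)-2-(benzyloxy)-1-(2,4,5-trimethoxyphenyl)propan-1-one F3, and give the tertiary carbinol (R)-2-(benzyloxy)-1,1-bis(2,4,5-trimethoxyphenyl)propan-1-ol F4 after an NH4Cl quench. Ionic hydrogenation (Et3SiH, TFA, CH2Cl2, −20 → 0 °C) ionises it to (R)-2-(benzyloxy)-1,1-bis(2,4,5-trimethoxyphenyl)propan-1-ylium F5, which takes hydride from the silane and gives 9.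
- Rationale: both C1–aryl bonds are made with carbanionic aryl donors. The only cation on the way is stabilised by two rings and meets an excess of hydride donor, so a shift from C2 has little driving force.

(b) Step 2.
- Risks: premature collapse of the aluminium hemiacetal would lead to over-reduction. Configurational purity at C2 may erode, and the sensitive aldehyde may hydrate or oligomerise during isolation.
- Fallback route: it sets out from 3 and returns at 5. Full reduction (LiAlH4, THF, 0 °C) gives the robust, purifiable (R)-2-(benzyloxy)propan-1-ol F6. This is oxidised under non-basic conditions (TEMPO cat., PhI(OAc)2, CH2Cl2, rt) to 5 immediately before the key step.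
- Rationale: a two-step redox detour replaces the delicate stop at the aldehyde level.

(c) Step 1.
- Risks: alkylation on the heterogeneous silver oxide may be sluggish or incomplete. Adventitious water may consume the benzyl bromide, and basic sites of the oxide may cause partial exchange of the C2–H next to the ester.
- Fallback route: it sets out from 1 and returns at 5, bypassing steps 1 and 2, and never alkylates next to a carbonyl group. Compound 1 is reduced (LiAlH4, THF) to (R)-propane-1,2-diol F7. Acetalisation (PhCH(OMe)2, CSA cat., CH2Cl2) gives (4R)-4-methyl-2-phenyl-1,3-dioxolane F8 as a mixture of C2 epimers. Regioselective reductive opening (DIBAL-H, CH2Cl2, 0 °C) then follows: aluminium binds the less hindered primary oxygen and cleaves the acetal C–O bond there. This leaves the benzyl group on the secondary oxygen and gives (R)-2-(benzyloxy)propan-1-ol F6, which is oxidised with TEMPO/PhI(OAc)2 as above to 5.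

**Further compounds**
F1 | step 3 | 1-bromo-2,4,5-trimethoxybenzene | COc1cc(OC)c(Br)cc1OC
F2 | step 3 | 2,4,5-trimethoxyphenyllithium | [Li]c1cc(OC)c(OC)cc1OC
F3 | step 3 | (R)-2-(benzyloxy)-1-(2,4,5-trimethoxyphenyl)propan-1-one | C[C@@H](OCc1ccccc1)C(=O)c1cc(OC)c(OC)cc1OC
F4 | step 3 | (R)-2-(benzyloxy)-1,1-bis(2,4,5-trimethoxyphenyl)propan-1-ol | C[C@@H](OCc1ccccc1)C(O)(c1cc(OC)c(OC)cc1OC)c1cc(OC)c(OC)cc1OC
F5 | step 3 | (R)-2-(benzyloxy)-1,1-bis(2,4,5-trimethoxyphenyl)propan-1-ylium | C[C@@H](OCc1ccccc1)[C+](c1cc(OC)c(OC)cc1OC)c1cc(OC)c(OC)cc1OC
F6 | step 2 | (R)-2-(benzyloxy)propan-1-ol | C[C@@H](OCc1ccccc1)CO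
F7 | step 1 | (R)-propane-1,2-diol | C[C@@H](O)CO
F8 | step 1 | (4R)-4-methyl-2-phenyl-1,3-dioxolane (C2 epimers) | C[C@@H]1COC(c2ccccc2)O1
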